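**Plan**

1. Ring numbering: C1 ring ketone, C2 the carbon bearing the 3-phenylpropanoyl group, C3 and C5 the enol carbons, C4 the prenyl-bearing sp2 carbon, C6 the quaternary carbon (OMe, prenyl). Retrosynthesis first masks the C3 hydroxyl as an ethyl enol ether, then cuts C3–C4 and C1–C2 while a C1–C4 bond is put back.
2. Enabling feature: after that operation C6, C1, C4 and C5 are the four ring atoms of 2-methoxy-2,4-diprenylcyclobutane-1,3-dione, whose carbonyls C1 and C5 are mirror images of each other. C2, C3, the C3 oxygen and the whole acyl chain are one molecule of 1-ethoxy-5-phenylpent-1-yn-3-one.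
3. The four-membered ring is cut further across C4–C5 and C6–C1 into methoxy(prenyl)ketene and a prenylated ethoxyalkyne. The ynone is cut at its ketone into ethoxyacetylene and a 3-phenylpropanoic acid derivative.
4. Forward: the four-membered ring is made first (ketene–ynol ether [2+2], then unmasking to the dione). The ynone is then inserted into the C1–C4 bond, which turns the four-membered ring into the six-membered ring in one operation. Enol ether hydrolysis ends the route.
5. Stereochemistry: C6 is the only stereocentre. Everything before the ring enlargement is racemic or achiral. C6 becomes (R) when a chiral Cu(OTf)2–bis(oxazoline) catalyst (divalent copper) decides which of the two enantiotopic carbonyls is attacked; C6 has no hydrogen and is not touched afterwards.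

Key step: step 9

Assumption: the sense of induction of the copper catalyst cannot be derived with certainty from models; the two ligand enantiomers are equally available, and whichever is found to give the (6R) product is the one to use.

**Route**

Step 1
Reactants: 1 methyl 2-methoxyacetate; 2 prenyl bromide (1-bromo-3-methylbut-2-ene)
Product: 4 methyl 2-methoxy-5-methylhex-4-enoate (racemic), via lithium ester enolate 3 (not isolated)
Conditions: LDA (1.05 equiv, commercial solution), THF, −78 °C; then 2, DMPU, −78 → −20 °C
Reagents that add atoms: none
Why: Alkylation of a kinetically formed, chelated α-alkoxy ester enolate with a reactive primary allylic bromide (SN2) is standard enolate chemistry, and the stereocentre formed is racemic and is erased again when the ketene is made in step 5.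

Step 2
Reactants: 4 methyl 2-methoxy-5-methylhex-4-enoate
Product: 5 2-methoxy-5-methylhex-4-enoic acid (racemic)
Conditions: LiOH·H2O, THF/H2O (3:1), 23 °C; then 1 M HCl to pH 2, 0 °C
Reagents that add atoms: lithium hydroxide, [Li+].[OH-]
Why: Saponification of an unhindered methyl ester, to which the ether and the trisubstituted alkene are inert.

Step 3
Reactants: 5 2-methoxy-5-methylhex-4-enoic acid
Product: 6 2-methoxy-5-methylhex-4-enoyl chloride (racemic; used crude)
Conditions: (COCl)2 (1.2 equiv), DMF (cat.), CH2Cl2, 0 → 23 °C; evaporate
Reagents that add atoms: oxalyl chloride, O=C(Cl)C(=O)Cl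
Why: Acid chloride formation through the Vilsmeier-type chloroiminium species runs at or below room temperature, where the isolated trisubstituted alkene does not add HCl at a useful rate.

Step 4
Reactants: 7 ethoxyacetylene; 2 prenyl bromide
Product: 9 1-ethoxy-5-methylhex-4-en-1-yne, via lithium ethoxyacetylide 8 (not isolated)
Conditions: n-BuLi (1.0 equiv), THF, −78 °C; then 2, DMPU, −78 → 23 °C
Reagents that add atoms: none
Why: Deprotonation of the terminal ynol ether and SN2 alkylation of the acetylide at the primary carbon of the allylic bromide, helped by the dipolar cosolvent, is the standard way to 1-alkoxy-1-alkynes.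

Step 5
Reactants: 6 2-methoxy-5-methylhex-4-enoyl chloride; 9 1-ethoxy-5-methylhex-4-en-1-yne
Product: 11 3-ethoxy-4-methoxy-2,4-bis(3-methylbut-2-en-1-yl)cyclobut-2-en-1-one (racemic), via methoxy(prenyl)ketene 10 (not isolated)
Conditions: 9 (1.5 equiv), Et3N (1.5 equiv), CH2Cl2, 40 °C, slow addition of 6
Reagents that add atoms: none
Why: Dehydrochlorination gives the alkoxy(alkyl)ketene, which undergoes the known thermal [2+2] cycloaddition of ketenes with electron-rich alkynyl ethers, the nucleophilic alkyl-bearing alkyne carbon bonding to the ketene carbonyl carbon so that the ethoxy carbon ends up next to the new quaternary carbon.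

Step 6
Reactants: 11 3-ethoxy-4-methoxy-2,4-bis(3-methylbut-2-en-1-yl)cyclobut-2-en-1-one
Product: 12 2-methoxy-2,4-bis(3-methylbut-2-en-1-yl)cyclobutane-1,3-dione (achiral; in equilibrium with its 3-hydroxycyclobutenone enol)
Conditions: 1 M aq HCl, THF, 0 → 23 °C
Reagents that add atoms: water, O
Why: Acid hydrolysis of the vinylogous ester (3-alkoxycyclobutenone to cyclobutane-1,3-dione) is a known unmasking, and enolisation at C4 then interconverts all stereoisomers so that the material behaves as one prochiral compound.

Step 7
Reactants: 13 3-phenylpropanoyl chloride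
Product: 14 N-methoxy-N-methyl-3-phenylpropanamide
Conditions: MeNHOMe·HCl (1.1 equiv), Et3N (2.2 equiv), CH2Cl2, 0 → 23 °C
Reagents that add atoms: N,O-dimethylhydroxylamine hydrochloride, CNOC.Cl
Why: Acylation of the hydroxylamine by the acid chloride (Weinreb amide formation) is fast and clean.

Step 8
Reactants: 7 ethoxyacetylene; 14 N-methoxy-N-methyl-3-phenylpropanamide
Product: 17 1-ethoxy-5-phenylpent-1-yn-3-one, via ethoxyethynylmagnesium bromide 15 (not isolated), via bromomagnesium hemiaminal chelate 16 (not isolated)
Conditions: 7 (1.5 equiv), EtMgBr (1.4 equiv), THF, 0 → 23 °C; then 14, 0 → 23 °C; sat. aq NH4Cl, 0 °C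
Reagents that add atoms: none
Why: Weinreb ketone synthesis with an alkynyl Grignard reagent, in which ethylmagnesium bromide metalates the terminal ynol ether, the acetylide adds once to the amide, the five-membered magnesium chelate holds the tetrahedral adduct until the quench and so prevents over-addition, and the cold, nearly neutral work-up spares the acid-sensitive alkoxy-ynone.

Step 9
Reactants: 12 2-methoxy-2,4-bis(3-methylbut-2-en-1-yl)cyclobutane-1,3-dione; 17 1-ethoxy-5-phenylpent-1-yn-3-one
Product: 20 (6R)-3-ethoxy-5-hydroxy-6-methoxy-4,6-bis(3-methylbut-2-en-1-yl)-2-(3-phenylpropanoyl)cyclohexa-2,4-dien-1-one, via allenolate Michael adduct 18 (not isolated), via bicyclic alkoxide 19 (not isolated)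
Conditions: Cu(OTf)2 (10 mol %), t-Bu-box [2,2'-(propane-2,2-diyl)bis(4-tert-butyl-4,5-dihydrooxazole), 11 mol %; the enantiomer that delivers (6R)-20], i-Pr2NEt (1.0 equiv), 4 Å MS, CH2Cl2, −40 → 0 °C, slow addition of 17 (1.1 equiv); pH 4 citrate buffer
Reagents that add atoms: none
Why: Proposed new method: the enolate of 12, whose only nucleophilic carbon is C4 because C6 carries no hydrogen, should add to the copper-activated ynone at the ethoxy-bearing alkyne carbon, the position fixed by the push-pull polarisation of the alkoxy-ynone (bond C3–C4), and the copper-bound allenolate 18 should then attack a ring carbonyl through C2 (bond C1–C2) to give the bicyclo[2.2.0]hexene alkoxide 19, whose retro-aldol cleavage of the shared C1–C4 bond delivers the six-membered enolate. The closest known reaction types are the formal insertion of arynes and of activated alkynes into the C–C bond of cyclic β-dicarbonyl compounds, which run through the same addition, cyclobutene-alkoxide and fragmentation sequence, and the catalytic desymmetrisation of 2,2-disubstituted cyclobutane-1,3-diones; neither a cyclobutanedione as the dicarbonyl partner nor an enantioselective version is established. The six-membered ring is thus not closed directly: a 4-exo-trig aldol closure builds the fused bicycle and fragmentation enlarges the four-membered ring by two carbons, the relief of the strain of two four-membered rings making this last event irreversible. The ring part of adduct 18 keeps the mirror plane through C4 and C6 and C4 returns to a trigonal carbon on fragmentation, so the configuration at C6 is decided solely by whether C1 or C5 is attacked; that choice is made by the Cu(OTf)2–bis(oxazoline) complex, which stays on the allenolate oxygen and binds one ring carbonyl in a closed aldol transition state with the C6 methoxy oxygen as an additional contact, and since the conjugate addition of so stabilised an enolate is reversible both faces of C4 feed the same favoured closure. The step needs C- instead of O-addition of the enolate, aldol closure faster than protonation of the allenolate and no racemic background reaction; these are served by the reversibility of O-addition, by full ionisation of the dione with a hindered amine so that no acid stronger than the ammonium ion is present, and by the low nucleophilicity of the enolate, which should add only to the copper-bound ynone.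

Step 10
Reactants: 20 (6R)-3-ethoxy-5-hydroxy-6-methoxy-4,6-bis(3-methylbut-2-en-1-yl)-2-(3-phenylpropanoyl)cyclohexa-2,4-dien-1-one
Product: 21 helihumulone
Conditions: 0.5 M aq HCl, THF, 0 → 23 °C
Reagents that add atoms: water, O
Why: The C3 ethoxy group belongs to a doubly activated vinylogous ester and is replaced by water through addition–elimination under acid mild enough to spare the prenyl groups, while C6, which has no hydrogen and two constitutionally different ring neighbours, can neither epimerise nor racemise through tautomerism.

**Compound list**

1 | methyl 2-methoxyacetate | COCC(=O)OC | starting material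
2 | prenyl bromide (1-bromo-3-methylbut-2-ene) | CC(C)=CCBr | starting material
3 | lithium enolate of methyl 2-methoxyacetate | COC=C(OC)O[Li] | intermediate (not isolated)
4 | methyl 2-methoxy-5-methylhex-4-enoate (racemic) | COC(CC=C(C)C)C(=O)OC | intermediate
5 | 2-methoxy-5-methylhex-4-enoic acid (racemic) | COC(CC=C(C)C)C(=O)O | intermediate
6 | 2-methoxy-5-methylhex-4-enoyl chloride (racemic) | COC(CC=C(C)C)C(=O)Cl | intermediate
7 | ethoxyacetylene (ethoxyethyne) | CCOC#C | starting material
8 | lithium ethoxyacetylide | CCOC#C[Li] | intermediate (not isolated)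
9 | 1-ethoxy-5-methylhex-4-en-1-yne | CCOC#CCC=C(C)C | intermediate
10 | methoxy(3-methylbut-2-en-1-yl)ketene | COC(CC=C(C)C)=C=O | intermediate (not isolated)
11 | 3-ethoxy-4-methoxy-2,4-bis(3-methylbut-2-en-1-yl)cyclobut-2-en-1-one (racemic) | CCOC1=C(CC=C(C)C)C(=O)C1(OC)CC=C(C)C | intermediate
12 | 2-methoxy-2,4-bis(3-methylbut-2-en-1-yl)cyclobutane-1,3-dione (achiral; cis and trans keto forms interconvert through the enol) | COC1(CC=C(C)C)C(=O)C(CC=C(C)C)C1=O | intermediate
13 | 3-phenylpropanoyl chloride | O=C(Cl)CCc1ccccc1 | starting material
14 | N-methoxy-N-methyl-3-phenylpropanamide | CON(C)C(=O)CCc1ccccc1 | intermediate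
15 | ethoxyethynylmagnesium bromide | CCOC#C[Mg]Br | intermediate (not isolated)
16 | bromomagnesium 1-ethoxy-3-[methoxy(methyl)amino]-5-phenylpent-1-yn-3-olate (hemiaminal chelate) | CCOC#CC(O[Mg]Br)(CCc1ccccc1)N(C)OC | intermediate (not isolated)
17 | 1-ethoxy-5-phenylpent-1-yn-3-one | CCOC#CC(=O)CCc1ccccc1 | intermediate
18 | 4-(1-ethoxy-3-oxido-5-phenylpenta-1,2-dien-1-yl)-2-methoxy-2,4-bis(3-methylbut-2-en-1-yl)cyclobutane-1,3-dione (allenolate; cis and trans forms at C4/C6) | CCOC(=C=C([O-])CCc1ccccc1)C1(CC=C(C)C)C(=O)C(OC)(CC=C(C)C)C1=O | intermediate (not isolated)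
19 | 3-ethoxy-6-methoxy-4,6-bis(3-methylbut-2-en-1-yl)-5-oxo-2-(3-phenylpropanoyl)bicyclo[2.2.0]hex-2-en-1-olate (drawn for addition on the C4 face cis to the C6 methoxy group) | CCOC1=C(C(=O)CCc2ccccc2)[C@]2([O-])[C@@](OC)(CC=C(C)C)C(=O)[C@]12CC=C(C)C | intermediate (not isolated)
20 | (6R)-3-ethoxy-5-hydroxy-6-methoxy-4,6-bis(3-methylbut-2-en-1-yl)-2-(3-phenylpropanoyl)cyclohexa-2,4-dien-1-one | CCOC1=C(C(=O)CCc2ccccc2)C(=O)[C@@](OC)(CC=C(C)C)C(O)=C1CC=C(C)C | intermediate
21 | helihumulone, (6R)-3,5-dihydroxy-6-methoxy-4,6-bis(3-methylbut-2-en-1-yl)-2-(3-phenylpropanoyl)cyclohexa-2,4-dien-1-one | CO[C@@]1(CC=C(C)C)C(=O)C(C(=O)CCc2ccccc2)=C(O)C(CC=C(C)C)=C1O | target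

**Count**

Total steps: 10. Longest linear sequence: 7 steps (1, 2, 3, 5, 6, 9, 10).

**The three steps most likely to fail**

The ring enlargement of step 9, the only step that rests on a proposed new method, is the riskiest. The allenolate may be protonated before it closes on the ring carbonyl, so that the sequence stalls after the conjugate addition. The enolate may also add through oxygen, or the closure may discriminate poorly between the two carbonyls and give low enantiomeric purity. The fallback uses known chemistry, sets out from 13 and 2 and returns at 21. Friedel–Crafts acylation of phloroglucinol with 13 (AlCl3, PhNO2) would give 3-phenyl-1-(2,4,6-trihydroxyphenyl)propan-1-one F1. Twofold C-prenylation of its phenolate with 2 (aq KOH, 0 °C) would give 1-[2,4,6-trihydroxy-3,5-bis(3-methylbut-2-en-1-yl)phenyl]-3-phenylpropan-1-one F2. Oxidative dearomatisation with PhI(OAc)2 in MeOH at −30 °C, in which methanol enters at a prenyl-bearing carbon para to a hydroxyl, would give racemic helihumulone F3. Preparative HPLC on a chiral stationary phase would then separate 21 from (6S)-helihumulone F4.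

The cycloaddition of step 5 comes second. Dimerisation or amine-induced oligomerisation of the ketene may outrun a slow cycloaddition with the hindered, disubstituted ynol ether. The fallback sets out from 6 and 7 and returns at 12, and makes step 4 unnecessary. Ketene 10 is generated as in step 5 but trapped with the parent ethoxyacetylene 7, the best-precedented ketenophile of this class, to give racemic 3-ethoxy-4-methoxy-4-(3-methylbut-2-en-1-yl)cyclobut-2-en-1-one F5. Hydrolysis as in step 6 would give 2-methoxy-2-(3-methylbut-2-en-1-yl)cyclobutane-1,3-dione F6. The second prenyl group is then put on C4 by Tsuji–Trost allylation (Pd(PPh3)4, zerovalent palladium, prenyl acetate, Et3N, THF), in which the soft dione enolate attacks the unsubstituted terminus of the prenyl–palladium intermediate and O-allylation is reversible, to reach 12.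

The final hydrolysis of step 10 comes third. Acid-promoted cyclisation of the freed enol hydroxyls onto the neighbouring prenyl double bonds (chroman-type ring formation), or hydration of those double bonds, may compete with the hydrolysis. The fallback carries a methyl in place of the ethyl group, sets out from 14 and 12 and returns at 21. Chloroacetaldehyde dimethyl acetal and LDA (3 equiv, THF, −78 → 0 °C) would generate in the flask lithium methoxyacetylide F7. It would add to 14 and give, through the lithium hemiaminal of the methoxy series F8, after a sat. aq NH4Cl quench, 1-methoxy-5-phenylpent-1-yn-3-one F9. Under the conditions of step 9 this ynone and 12 should pass through the allenolate adduct of the methoxy series F10 and the bicyclic alkoxide of the methoxy series F11 to (6R)-5-hydroxy-3,6-dimethoxy-4,6-bis(3-methylbut-2-en-1-yl)-2-(3-phenylpropanoyl)cyclohexa-2,4-dien-1-one F12. Its vinylogous-ester O–CH3 bond is then cut by chloride (LiCl, DMSO, 100 °C; SN2 at the methyl carbon, no acid, the C6 alkyl methyl ether being inert), and mild acidification with dilute HCl gives 21.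

**Further compounds**

F1 | step 9 | 3-phenyl-1-(2,4,6-trihydroxyphenyl)propan-1-one | O=C(CCc1ccccc1)c1c(O)cc(O)cc1O
F2 | step 9 | 1-[2,4,6-trihydroxy-3,5-bis(3-methylbut-2-en-1-yl)phenyl]-3-phenylpropan-1-one | O=C(CCc1ccccc1)c1c(O)c(CC=C(C)C)c(O)c(CC=C(C)C)c1O
F3 | step 9 | racemic helihumulone | COC1(CC=C(C)C)C(=O)C(C(=O)CCc2ccccc2)=C(O)C(CC=C(C)C)=C1O
F4 | step 9 | (6S)-helihumulone | CO[C@]1(CC=C(C)C)C(=O)C(C(=O)CCc2ccccc2)=C(O)C(CC=C(C)C)=C1O
F5 | step 5 | 3-ethoxy-4-methoxy-4-(3-methylbut-2-en-1-yl)cyclobut-2-en-1-one (racemic) | CCOC1=CC(=O)C1(OC)CC=C(C)C
F6 | step 5 | 2-methoxy-2-(3-methylbut-2-en-1-yl)cyclobutane-1,3-dione | COC1(CC=C(C)C)C(=O)CC1=O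
F7 | step 10 | lithium methoxyacetylide | COC#C[Li]
F8 | step 10 | lithium hemiaminal of the methoxy series, lithium 1-methoxy-3-[methoxy(methyl)amino]-5-phenylpent-1-yn-3-olate | COC#CC(O[Li])(CCc1ccccc1)N(C)OC
F9 | step 10 | 1-methoxy-5-phenylpent-1-yn-3-one | COC#CC(=O)CCc1ccccc1
F10 | step 10 | allenolate adduct of the methoxy series | COC(=C=C([O-])CCc1ccccc1)C1(CC=C(C)C)C(=O)C(OC)(CC=C(C)C)C1=O
F11 | step 10 | bicyclic alkoxide of the methoxy series | COC1=C(C(=O)CCc2ccccc2)[C@]2([O-])[C@@](OC)(CC=C(C)C)C(=O)[C@]12CC=C(C)C
F12 | step 10 | (6R)-5-hydroxy-3,6-dimethoxy-4,6-bis(3-methylbut-2-en-1-yl)-2-(3-phenylpropanoyl)cyclohexa-2,4-dien-1-one | COC1=C(C(=O)CCc2ccccc2)C(=O)[C@@](OC)(CC=C(C)C)C(O)=C1CC=C(C)C
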